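Readings and results are simulated from invented constants; the scatter is artificial.

At the first reading of the birch run, 27 min, Pdt stood at 4.50% of the Sbt charged, and the meeting opened on that reading.

| flask | Sbt | Ctl | Pdt | time |
|---|---|---|---|---|
| birch | 100 mM | 5.00 mM |  |  |
| cedar | 200 mM | 5.00 mM |  |  |
| alder | 100 mM | 15.0 mM |  |  |
| elm | 100 mM | 5.00 mM | 50.0 mM |  |
| larch | 33.0 mM | 1.70 mM |  | 160 min |

- birch run (time / min: [Pdt] / mM): 27: 4.5; 53: 12.0; 80: 27.4; 110: 49.5; 130: 65.2; 160: 83.1
- cedar run (time / min: [Pdt] / mM): 27: 13.2; 53: 58.1; 80: 137.1; 110: 186.5; 130: 195.9; 160: 199.5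
- alder run (time / min: [Pdt] / mM): 27: 11.2; 53: 28.3; 80: 50.6; 110: 72.4; 130: 84.0; 160: 92.8
- elm run (time / min: [Pdt] / mM): 27: 96.6; 53: 128.9; 80: 143.1; 110: 147.9; 130: 149.4; 160: 150.2

(scatter of a reading: 0.3 mM)

- Overall: Sbt -> Pdt, with Ctl as catalyst.
- Constant volume, constant temperature.
- Readings of a species count what is bound in complexes too.
- An order is taken over about fifteen percent of the charge, up and down.

- apparent order in [Ctl] of the starting rate, round the charge of the birch run (the rate where two percent of its Sbt have turned into Pdt)
- apparent order in [Sbt] of the starting rate, round the charge of the birch run (the rate where two percent of its Sbt have turned into Pdt) (one fixed amount of Pdt, the same in the runs compared)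
- Pdt in the larch run at 160 min, as a share of the Sbt charged

I proposed to treat the Pdt path (autocatalysis) as a correction to the birch rate at two percent turned. The mean birch rate up to the first reading was 0.00167 min⁻¹, as a fraction of the charge, and I took it as the rate at that point.

For the size of the correction I turned to the elm run, seeded with half a charge of Pdt. Its first interval ran ten times as fast as the birch run, so I gave that interval wholly to the Pdt path. The S-curve through its start and first reading gives a Pdt constant of 0.0318 min⁻¹. Multiplied by the fractions of Pdt and Sbt, it gives the fraction of the charge turned per minute.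

At two percent turned in the birch run, the correction is 6.22 × 10⁻⁴ min⁻¹. That leaves a Ctl part of 0.00104 min⁻¹, larger than the correction. The Ctl share, the fraction of the rate left after the Pdt path is taken away, 0.627, was my figure for the order in Ctl, on the assumption that the Ctl part follows Ctl in proportion and the correction does not follow it. I took both parts to follow Sbt in proportion at a fixed amount of Pdt, and on that assumption put the order in Sbt at one.

The forecast gave 0.6 for Ctl, lower than my share, 0.95 for Sbt and 14.5% for the larch run, holding that “the Pdt path barely depends on Ctl”. I offered no figure for the larch run.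

    Ctl + Sbt ⇌ Ctl.Sbt, settled at all times (1.520 L mol⁻¹)
    Ctl.Sbt → Pdt + Ctl (0.1806 min⁻¹)
    Sbt + Pdt → 2 Pdt (0.3030 L mol⁻¹ min⁻¹)
    2 Ctl → 2 X (0.6540 L mol⁻¹ min⁻¹)

The flask gives orders of 0.63 in Ctl and 0.99 in Sbt, and in the larch run 14.1% of the Sbt charged stands as Pdt at 160 min. The rate in the birch run at two percent turned is 0.00168 min⁻¹ of the charge. The alder run was charged with 3.00 times the Ctl of the birch run, so the Ctl part multiplied by that ratio, plus the same correction, comes to 0.00376 min⁻¹, and the Ctl share of 0.627 becomes 0.834. The rate in the alder run at two percent turned is 0.00378 min⁻¹ of the charge.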